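(The constants used here stand for no real mixture; no experiment stands behind them.)

Starting material in each set-up below leaves by two exits, whose rates per unit of it are the two numbers compared here. It goes to product with the first-order constant kP = 0.84 s⁻¹, and to homo dimer with kDc, where c is the free starting material concentration and kD = 38.0 M⁻¹ s⁻¹ is twice the step's constant, since two are used at each turn. Their ratio is the split, S = kP/(kDc), a selectivity factor that grows as c falls; its value at the charge, the split at the charge, is 1.11.

| flask | starting material | remark | time |
|---|---|---|---|
| Sunday's | 0.020 M | one stirred flow tank at steady state, fed with the mixture as stated, mean residence time 50 s |  |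
| Wednesday's | 0.020 M | a tube with plug flow, the mixed feed as stated, residence time 50 s | 50 s |
| Tuesday's | 0.020 M | a closed flask charged with all of it at once and left for 50 s | 50 s |
| Saturday's | 0.020 M | a single well-mixed tank run continuously and read at steady state, 150 s in it on average |  |

    starting material → product (k1 = 0.84 s⁻¹)
    2 starting material → homo dimer (k2 = 19 M⁻¹ s⁻¹)
    starting material ⇌ intermediate B (K3 = 0.87, k3 = 0.52 s⁻¹)
    starting material ⇌ intermediate A (K4 = 0.87, k4 = 1.6 s⁻¹)
    intermediate A ⇌ intermediate C (K5 = 2.6, k5 = 0.029 s⁻¹)

1. the set-up with the highest amount of product at the outlet or at the end, in percent of the starting material put in ("none" if the first two lie within 2 percentage points) (Sunday's / Wednesday's / Tuesday's / Saturday's / none)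
2. amount of product at the outlet or at the end, in percent of the starting material put in, Sunday's
3. amount of product at the outlet or at the end, in percent of the starting material put in, Wednesday's
4. amount of product at the outlet or at the end, in percent of the starting material put in, Tuesday's
5. amount of product at the outlet or at the end, in percent of the starting material put in, Saturday's

- percentages count the starting material that a species holds: one homo dimer counts as two
- where a step has two of a species, its rate is k times that concentration squared, and two are used at each turn
- the stated concentrations are those of everything mixed, before any reaction; amounts are the same in each set-up
- run time (Wednesday's): 50 s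

In this hand reckoning, Tuesday's flask and Wednesday's tube both begin at that split, and the reckoning goes no further for them. Each tank holds a single low c. With intermediates B and A assumed in equilibrium with starting material and intermediate C set aside, the balance reads c = F/(H + (kP + kDc)τ), where F is the fed concentration, τ the mean residence time and H = 2.74 is one plus the two equilibrium constants. Since c stands on both sides, the dimer term is first dropped, which gives 4.47 × 10⁻⁴ M for Sunday's tank and 1.55 × 10⁻⁴ M for Saturday's. Putting those back gives 4.39 × 10⁻⁴ M and 1.54 × 10⁻⁴ M. The splits are then 50.4 and 143, both far above the charge's, and kPτc/F puts product at 92.1% for Sunday's and 97.2% for Saturday's.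

The forecast chose Saturday's, with 90.7% for Sunday's, 80.5% for Wednesday's, 80.5% for Tuesday's and 96.2% for Saturday's, both tank figures below this reckoning, on the ground that “the tanks hold the starting material very dilute”.

The simulation gives 90.7% for Sunday's, 81.0% for Wednesday's, 81.0% for Tuesday's and 96.2% for Saturday's, so Saturday's is best.

Saturday's tank stood at 1.53 × 10⁻⁴ M, which puts its split at 145, against 51.2 at the 4.32 × 10⁻⁴ M of Sunday's tank. The main reason for the product in Saturday's tank is the back reaction of intermediate A to starting material: with it taken away, product there falls from 96.2% to 34.2%, and the best set-up changes. A closed flask like Tuesday's but charged with 0.050 M starts at a split of 0.442, below 1.11, and after 50.0 s holds 65.5% product and 33.3% homo dimer.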